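**Retrosynthetic overview**

- The target is reached from its C5 methyl ether by a final ether cleavage; this one methyl group is the regiochemical control element of the whole route.
- The methyl ether is cut at O1–C2 (ring B, intramolecular Mitsunobu etherification with inversion at C2) and at C8–geranyl (asymmetric allylic dearomatisation). Both events run in one flask from a flat hexasubstituted benzene and geranyl tert-butyl carbonate: ring A is dearomatised first, ring B is closed second.
- Enabling feature: once ring A is dearomatised, its enol oxygen on C8a is acidic and sits 1,5 to the carbinol carbon C2 of the 3-hydroxybutanoyl chain on C4a. The methyl ether on the C5 oxygen caps the only other oxygen that could reach C2, and leaves C8 as the one ring carbon between two free phenolic oxygens.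
- The arene comes from commercial 2',4'-dihydroxy-6'-methoxyacetophenone by C-methylation, C-prenylation, Claisen condensation and asymmetric hydrogenation of the 1,3-diketone (sets the carbinol); the carbonate comes from geraniol.

Key step: step 6

Remark: the ligand antipode that gives the (R)-quaternary carbon on this arene cannot be predicted, so it is to be found by trial; the diketone and the dearomatised enol are drawn as single tautomers.

**Step 1**
Reactants: 1 1-(2,4-dihydroxy-6-methoxyphenyl)ethan-1-one
Product: 2 1-(2,4-dihydroxy-6-methoxy-3-methylphenyl)ethan-1-one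
Conditions: MeI (1.1 equiv), KOH, MeOH, 0 °C to rt
Reagents that add atoms: iodomethane CI
Why: Base-mediated C-methylation of the ambident phenoxide should go to C3, the ring carbon between the two free hydroxyls and therefore the most nucleophilic, ahead of C5 next to the methyl ether; no stereocenter forms.

**Step 2**
Reactants: 2 1-(2,4-dihydroxy-6-methoxy-3-methylphenyl)ethan-1-one
Product: 3 1-[2,4-dihydroxy-6-methoxy-3-methyl-5-(3-methylbut-2-en-1-yl)phenyl]ethan-1-one
Conditions: prenyl bromide (1.1 equiv), 10% aq. KOH, 0 °C to rt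
Reagents that add atoms: prenyl bromide (1-bromo-3-methylbut-2-ene) CC(C)=CCBr
Why: Aqueous-base C-prenylation of the phenoxide (Friedel–Crafts-type C-alkylation) should go to C5, the only ring carbon that still carries hydrogen and whose alkylation keeps the ring aromatic; no stereocenter forms.

**Step 3**
Reactants: 3 1-[2,4-dihydroxy-6-methoxy-3-methyl-5-(3-methylbut-2-en-1-yl)phenyl]ethan-1-one
Product: 4 1-[2,4-dihydroxy-6-methoxy-3-methyl-5-(3-methylbut-2-en-1-yl)phenyl]butane-1,3-dione
Conditions: LiN(SiMe3)2 (4.5 equiv), THF, −78 °C; EtOAc, −78 °C to rt; AcOH quench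
Reagents that add atoms: ethyl acetate CCOC(C)=O
Why: Crossed Claisen condensation of the lithium enolate of the aryl methyl ketone with ethyl acetate, the phenols being held as lithium phenoxides by the excess amide base, should give the 1,3-diketone, which is expected to equilibrate with its enol and with the cyclic hemiketal at the free ortho hydroxyl; no stereocenter is set.

**Step 4**
Reactants: 4 1-[2,4-dihydroxy-6-methoxy-3-methyl-5-(3-methylbut-2-en-1-yl)phenyl]butane-1,3-dione
Product: 5 (3R)-1-[2,4-dihydroxy-6-methoxy-3-methyl-5-(3-methylbut-2-en-1-yl)phenyl]-3-hydroxybutan-1-one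
Conditions: [RuCl(p-cymene)((R)-BINAP)]Cl (1 mol%), H2 (50 bar), EtOH, 40 °C
Reagents that add atoms: none
Why: Noyori asymmetric hydrogenation of a 1,3-diketone should reduce only the chelating methyl ketone of the open form, leaving the deactivated, doubly ortho-substituted aryl ketone and the trisubstituted alkene untouched, and the (R)-BINAP ligand is expected to give the (R)-carbinol by analogy with β-keto esters.

**Step 5**
Reactants: 6 geraniol [(2E)-3,7-dimethylocta-2,6-dien-1-ol]
Product: 7 tert-butyl (2E)-3,7-dimethylocta-2,6-dien-1-yl carbonate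
Conditions: Boc2O, DMAP (10 mol%), CH2Cl2, 0 °C to rt
Reagents that add atoms: di-tert-butyl dicarbonate CC(C)(C)OC(=O)OC(=O)OC(C)(C)C
Why: DMAP-catalysed acylation of the primary allylic alcohol should give the mixed carbonate, a π-allyl precursor that releases only CO2 and tert-butanol on ionisation, with the E alkene untouched.

**Step 6**
Reactants: 5 (3R)-1-[2,4-dihydroxy-6-methoxy-3-methyl-5-(3-methylbut-2-en-1-yl)phenyl]-3-hydroxybutan-1-one; 7 tert-butyl (2E)-3,7-dimethylocta-2,6-dien-1-yl carbonate
Product: 9 (2S,8R)-8-[(2E)-3,7-dimethylocta-2,6-dien-1-yl]-5-methoxy-2,8-dimethyl-6-(3-methylbut-2-en-1-yl)-2,3-dihydro-4H-chromene-4,7(8H)-dione, via dearomatised enol 8 (not isolated)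
Conditions: Pd2(dba)3·CHCl3 (2.5 mol%), trans-N,N'-bis[2-(diphenylphosphanyl)benzoyl]cyclohexane-1,2-diamine (7.5 mol%, using the enantiomer that gives the (R)-quaternary carbon), THF, 0 °C to rt, Ar; then PPh3 (1.5 equiv), DIAD (1.5 equiv), 0 °C to rt
Reagents that add atoms: none
Why: Proposed new method: zerovalent palladium ionises 7 to a π-geranyl complex (CO2 and tert-butoxide leave), and the phenoxide of 5 attacks the unsubstituted allyl terminus through C3, the only ring carbon between two free phenolic oxygens, so that ring A is dearomatised to the acidic enol 8 with a linear E-geranyl group on the new quaternary carbon. The closest known reactions are the asymmetric Tsuji–Trost allylic dearomatisation of naphthols and substituted phenols with this ligand class and the racemic palladium-catalysed dearomative allylation of acylphloroglucinols, and as there the configuration of the quaternary carbon is set by the chiral ligand pocket, which must tell apart the two faces of the flat arene (acyl/OH flank against prenyl/OH flank). PPh3 and DIAD then turn the secondary alcohol into an alkoxyphosphonium ion while the betaine deprotonates the enol (estimated pKa near 5), and the enolate oxygen on C5 of 8, the future O1, displaces Ph3PO at the carbinol carbon in an intramolecular Mitsunobu etherification (precedented for chroman-4-ones from 2-hydroxyaryl β-hydroxy ketones) that closes ring B in the 6-exo-tet mode. C2 is not created here but inverted, so the (R)-carbinol of step 4 becomes the (S)-ether by SN2 displacement, independently of the quaternary centre. The step needs O- over C-cyclisation and one enol oxygen over the other, and the substrate secures both: the C3 methyl ether of 8 caps the only other oxygen within reach of C2, and attack through carbon or through the acyl oxygen would give four-membered rings. β-Elimination to the crotonyl ketone, which would erase C2, is disfavoured because the substrate reacts as its enolate, and running both stages in one flask (tert-butanol, the only protic by-product, is inert under Mitsunobu conditions) avoids isolating 8, which could cyclodehydrate through its hemiketal with retention.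

**Step 7**
Reactants: 9 (2S,8R)-8-[(2E)-3,7-dimethylocta-2,6-dien-1-yl]-5-methoxy-2,8-dimethyl-6-(3-methylbut-2-en-1-yl)-2,3-dihydro-4H-chromene-4,7(8H)-dione
Product: 10 (2S,8R)-8-[(2E)-3,7-dimethylocta-2,6-dien-1-yl]-5-hydroxy-2,8-dimethyl-6-(3-methylbut-2-en-1-yl)-2,3-dihydro-4H-chromene-4,7(8H)-dione
Conditions: MgI2·OEt2 (3 equiv), toluene/Et2O, rt; then cold 0.5 M HCl
Reagents that add atoms: none
Why: In this chelation-assisted SN2 ether cleavage magnesium should bind between the C4 carbonyl and the C5 methoxy oxygen, iodide attacks the methyl group and the vinylogous acid leaves as its magnesium enolate (a far better leaving group than anything at the secondary C2–O1 bond), while the neutral, non-basic medium should leave C2 (no retro-oxa-Michael opening), the quaternary carbon and the prenyl and geranyl alkenes untouched.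

**Compound list**

1 | 1-(2,4-dihydroxy-6-methoxyphenyl)ethan-1-one (2',4'-dihydroxy-6'-methoxyacetophenone) | CC(=O)c1c(O)cc(O)cc1OC | starting material
2 | 1-(2,4-dihydroxy-6-methoxy-3-methylphenyl)ethan-1-one | CC(=O)c1c(O)c(C)c(O)cc1OC | intermediate
3 | 1-[2,4-dihydroxy-6-methoxy-3-methyl-5-(3-methylbut-2-en-1-yl)phenyl]ethan-1-one | CC(=O)c1c(O)c(C)c(O)c(CC=C(C)C)c1OC | intermediate
4 | 1-[2,4-dihydroxy-6-methoxy-3-methyl-5-(3-methylbut-2-en-1-yl)phenyl]butane-1,3-dione (diketo form) | CC(=O)CC(=O)c1c(O)c(C)c(O)c(CC=C(C)C)c1OC | intermediate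
5 | (3R)-1-[2,4-dihydroxy-6-methoxy-3-methyl-5-(3-methylbut-2-en-1-yl)phenyl]-3-hydroxybutan-1-one | C[C@@H](O)CC(=O)c1c(O)c(C)c(O)c(CC=C(C)C)c1OC | intermediate
6 | geraniol [(2E)-3,7-dimethylocta-2,6-dien-1-ol] | CC(C)=CCC/C(C)=C/CO | starting material
7 | tert-butyl (2E)-3,7-dimethylocta-2,6-dien-1-yl carbonate | CC(C)=CCC/C(C)=C/COC(=O)OC(C)(C)C | intermediate
8 | (6R)-6-[(2E)-3,7-dimethylocta-2,6-dien-1-yl]-5-hydroxy-4-[(3R)-3-hydroxybutanoyl]-3-methoxy-6-methyl-2-(3-methylbut-2-en-1-yl)cyclohexa-2,4-dien-1-one | CC(C)=CCC/C(C)=C/C[C@@]1(C)C(=O)C(CC=C(C)C)=C(OC)C(C(=O)C[C@@H](C)O)=C1O | intermediate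
9 | (2S,8R)-8-[(2E)-3,7-dimethylocta-2,6-dien-1-yl]-5-methoxy-2,8-dimethyl-6-(3-methylbut-2-en-1-yl)-2,3-dihydro-4H-chromene-4,7(8H)-dione | CC(C)=CCC/C(C)=C/C[C@@]1(C)C(=O)C(CC=C(C)C)=C(OC)C2=C1O[C@@H](C)CC2=O | intermediate
10 | (2S,8R)-8-[(2E)-3,7-dimethylocta-2,6-dien-1-yl]-5-hydroxy-2,8-dimethyl-6-(3-methylbut-2-en-1-yl)-2,3-dihydro-4H-chromene-4,7(8H)-dione | CC(C)=CCC/C(C)=C/C[C@@]1(C)C(=O)C(CC=C(C)C)=C(O)C2=C1O[C@@H](C)CC2=O | target

**Step count**

Total step count: 7. Longest linear sequence: 6 (steps 1, 2, 3, 4, 6, 7).

**Steps most likely to fail**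

Step 6. The ligand may discriminate poorly between the two faces of the arene, giving low selectivity at the quaternary carbon. Other failure processes are attack at the prenyl-bearing carbon, loss of alkene geometry by π–σ–π isomerisation, and elimination during the Mitsunobu stage. The fallback sets out from 5 and 7 and returns at 9, using known chemistry only. The geranyl group is introduced without asymmetric induction by the known racemic dearomative Tsuji–Trost allylation of acylphloroglucinols [Pd(PPh3)4, THF, rt]. This should give 8 together with its epimer at the quaternary carbon, (6S)-6-[(2E)-3,7-dimethylocta-2,6-dien-1-yl]-5-hydroxy-4-[(3R)-3-hydroxybutanoyl]-3-methoxy-6-methyl-2-(3-methylbut-2-en-1-yl)cyclohexa-2,4-dien-1-one F1. The mixture is then cyclised in a separate flask under standard Mitsunobu conditions (PPh3, DIAD, THF, 0 °C) to 9 and its C8 epimer, (2S,8S)-8-[(2E)-3,7-dimethylocta-2,6-dien-1-yl]-5-methoxy-2,8-dimethyl-6-(3-methylbut-2-en-1-yl)-2,3-dihydro-4H-chromene-4,7(8H)-dione F2. These are diastereomers because C2 is already fixed from step 4, so they are to be separated by preparative HPLC, at the cost of the unwanted half, before 9 goes on to step 7.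

Step 4. The cyclic hemiketal form of 4 may dehydrate to the aromatic 2-methylpyranone under the slightly acidic hydrogenation medium, and the catalyst may be inhibited by the free phenols or fail to distinguish the two carbonyl groups. The fallback sets out from 3 and returns at 5. Aldol addition of the trilithio derivative of 3 [LiN(iPr)2, THF, −78 °C] to acetaldehyde should give the racemic carbinol, 1-[2,4-dihydroxy-6-methoxy-3-methyl-5-(3-methylbut-2-en-1-yl)phenyl]-3-hydroxybutan-1-one F3. This is resolved by lipase-catalysed transesterification (immobilised Candida antarctica lipase B, vinyl acetate, MTBE, rt). By the usual enantiopreference of this lipase for secondary alcohols, the (R)-alcohol is expected to be acetylated to (2R)-4-[2,4-dihydroxy-6-methoxy-3-methyl-5-(3-methylbut-2-en-1-yl)phenyl]-4-oxobutan-2-yl acetate F4. The unreacted (3S)-1-[2,4-dihydroxy-6-methoxy-3-methyl-5-(3-methylbut-2-en-1-yl)phenyl]-3-hydroxybutan-1-one F5 is separated by chromatography. Lipase-catalysed butanolysis of F4 (n-butanol, MTBE) then releases 5 under neutral conditions, so that no base touches the β-acyloxy ketone.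

Step 2. O-Alkylation and dearomatising alkylation at the methyl-bearing carbon may compete with the wanted C-alkylation, and a second prenylation may follow. The fallback sets out from 2 and returns at 3. The non-chelated 4-hydroxyl is alkylated with 3-chloro-3-methylbut-1-yne (K2CO3, KI, CuI cat., acetone, reflux) to 1-{2-hydroxy-6-methoxy-3-methyl-4-[(2-methylbut-3-yn-2-yl)oxy]phenyl}ethan-1-one F6. Semihydrogenation (H2, Pd/CaCO3 poisoned with Pb(OAc)2, quinoline, EtOAc) gives 1-{2-hydroxy-6-methoxy-3-methyl-4-[(2-methylbut-3-en-2-yl)oxy]phenyl}ethan-1-one F7. Aromatic Claisen rearrangement (N,N-diethylaniline, 130 °C) can end only at C5, the one free ortho position, and delivers the linear prenyl group of 3.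

**Further compounds**

F1 | step 6 | (6S)-6-[(2E)-3,7-dimethylocta-2,6-dien-1-yl]-5-hydroxy-4-[(3R)-3-hydroxybutanoyl]-3-methoxy-6-methyl-2-(3-methylbut-2-en-1-yl)cyclohexa-2,4-dien-1-one | CC(C)=CCC/C(C)=C/C[C@]1(C)C(=O)C(CC=C(C)C)=C(OC)C(C(=O)C[C@@H](C)O)=C1O
F2 | step 6 | (2S,8S)-8-[(2E)-3,7-dimethylocta-2,6-dien-1-yl]-5-methoxy-2,8-dimethyl-6-(3-methylbut-2-en-1-yl)-2,3-dihydro-4H-chromene-4,7(8H)-dione | CC(C)=CCC/C(C)=C/C[C@]1(C)C(=O)C(CC=C(C)C)=C(OC)C2=C1O[C@@H](C)CC2=O
F3 | step 4 | racemic 1-[2,4-dihydroxy-6-methoxy-3-methyl-5-(3-methylbut-2-en-1-yl)phenyl]-3-hydroxybutan-1-one | CC(O)CC(=O)c1c(O)c(C)c(O)c(CC=C(C)C)c1OC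
F4 | step 4 | (2R)-4-[2,4-dihydroxy-6-methoxy-3-methyl-5-(3-methylbut-2-en-1-yl)phenyl]-4-oxobutan-2-yl acetate | C[C@@H](OC(C)=O)CC(=O)c1c(O)c(C)c(O)c(CC=C(C)C)c1OC
F5 | step 4 | (3S)-1-[2,4-dihydroxy-6-methoxy-3-methyl-5-(3-methylbut-2-en-1-yl)phenyl]-3-hydroxybutan-1-one | C[C@H](O)CC(=O)c1c(O)c(C)c(O)c(CC=C(C)C)c1OC
F6 | step 2 | 1-{2-hydroxy-6-methoxy-3-methyl-4-[(2-methylbut-3-yn-2-yl)oxy]phenyl}ethan-1-one | CC(=O)c1c(O)c(C)c(OC(C)(C)C#C)cc1OC
F7 | step 2 | 1-{2-hydroxy-6-methoxy-3-methyl-4-[(2-methylbut-3-en-2-yl)oxy]phenyl}ethan-1-one | CC(=O)c1c(O)c(C)c(OC(C)(C)C=C)cc1OC
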